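The vessel is stirred and isothermal at constant volume. In it, starting complex takes up incoming ligand twice over, and we want the complex with one exchanged from either of two recipes.

the same everywhere: starting complex 0.050 M

| charge | incoming ligand | leaving ligand | remark | time |
|---|---|---|---|---|
| beta | 0.055 M (fed, over 6.0 h) | 0.12 M | run made earlier |  |
| zeta | 0.055 M (fed, over 6.0 h) | 0.19 M | run made earlier |  |
| Saturday's | 0.0550 M (fed, over 6.0 h) | 0.250 M |  | 6.0 h |
| Friday's | 0.0550 M | 0.250 M | everything together at the start | 2.0 h |

| run | time / h | complex with one exchanged / % | starting complex / % |
|---|---|---|---|
| beta | 0.667 | 4.9 | 95.7 |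
| beta | 1.33 | 10.4 | 86.2 |
| beta | 2.00 | 17.1 | 79.5 |
| beta | 3.00 | 22.3 | 71.0 |
| beta | 4.00 | 26.5 | 64.1 |
| zeta | 0.333 | 0.7 | 96.3 |
| zeta | 0.833 | 6.9 | 91.8 |
| zeta | 1.50 | 13.3 | 87.7 |
| zeta | 2.50 | 18.1 | 75.6 |
| zeta | 4.00 | 24.8 | 62.9 |

(readings scatter by 1 percentage point)



1. which of the two ends with the higher amount of complex with one exchanged, in percent of the starting complex charged ("neither" if they lie within 2 percentage points) (Saturday's / Friday's / neither)
2. complex with one exchanged at the end, in percent of the starting complex charged, Saturday's
3. complex with one exchanged at the end, in percent of the starting complex charged, Friday's

I write m for the fraction of starting complex left, a for the fraction with one exchanged, and b for the remainder, taken as complex with two exchanged. I assume both exchanges run first order in incoming ligand, so its concentration and the dosing divide out of da/dm. Integrating gives a = (m^s − m)/(1 − s), where s is the ratio of the second rate constant to the first, the selectivity factor.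

Since b grows as s times the area of a against ln(1/m), I take b at 4.00 h over trapezoids through the beta and zeta rows. That reads s = 1.65. Setting da/dm to zero puts the top of the curve at m = 46.3%, with the peak share, a = s^(s/(1 − s)), at 28.0%.

Reaching that peak takes a + 2b = 0.794 of ligand per starting complex. The runs put 64.6% of the fed ligand onto complex, so Saturday's gets 0.710, less than the peak needs. The top of the curve is flat, though, so expect about the peak share in Saturday's when you come in. Friday's holds the same charge, and if the same share arrives I expect the same a, though no reading tests that share. So I say neither. Don't add more ligand: past the top of this curve a falls.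

The forecast, reading that “dissociation looks rate-limiting and capture efficient”, gives Saturday's, with 28% and 17%, and parts from me on Friday's.

The flasks give neither: 28.7% for Saturday's and 28.2% for Friday's.

    starting complex + incoming ligand → leaving ligand + complex with one exchanged (k = 0.738 /M/min)
    complex with one exchanged + incoming ligand → leaving ligand + complex with two exchanged (k = 1.16 /M/min)
    2 incoming ligand → self-condensation product (k = 0.210 /M/min)
    incoming ligand → decomposed reagent (k = 0.0147 /min)

Both end about at the peak share of 28.0%. Friday's stops there mainly because its incoming ligand is consumed, with 0.144% of its charge left after 2.00 h: with that consumption taken away, Friday's stands at 1.26% rather than 28.2%.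

A neighbour of Friday's charged with 0.013 M of starting complex has 4.23 of ligand per complex, more than the peak needs, so I expect it to pass the top and hold a near 28.0% at best. It gives 26.8%, with 41.2% as complex with two exchanged.

(All runs come from a simulation for an exercise; the scatter is artificial.)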